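**Retrosynthetic overview**

1. The diacetate is traced back to the free 1,2-diol and its bis-silyl ether. The bond between the alkene carbon C3 (the carbon carrying the exocyclic =CH2) and the carbinol carbon C2 is cut, giving a C18 terminal alkyne and (tert-butyldimethylsilyloxy)acetaldehyde, joined by a nickel-catalysed, carbene-ligand-controlled reductive coupling with a silane (decane numbering: C1 = CH2OAc, C2 = CHOAc, C10 = CH2 on the ring).
2. Enabling feature: the array C3(=CH2)–C2H(O)–C1H2(O) is a 2-alkyl allylic alcohol, so C3 and its methylene are the two carbons of a terminal alkyne and the C2–O bond is an aldehyde carbonyl. One operation makes the C3–C2 bond, the 1,1-disubstituted alkene and the C2 stereocentre and leaves O2 silylated; ring A (the tetrahydropyran, both carbons next to oxygen fully substituted) and the saturated chain are inert to zerovalent nickel.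
3. The alkyne comes from a primary iodide and acetylide (C4–C3). Its chain comes from a Wittig reaction at C9=C10 between the ring A aldehyde and a citronellyl-derived hydroxyalkyl ylide, followed by hydrogenation.
4. Ring A, the only ring, is closed first (step 1) by alkoxymercuration of (R)-linalool, which supplies the quaternary C–O stereocentre. (R)-Citronellyl bromide supplies the methyl stereocentre. The three stereocentres are too far apart for relay, so C2 is set by the catalyst in the key step.

Key step: step 9

Assumption: commercial (R)-(−)-linalool and (R)-(−)-citronellyl bromide are taken as enantiomerically pure; L·HBF4 in step 9 is an enantiopure, twofold-symmetric trans-4,5-diphenyl-1,3-bis(2,6-dialkylphenyl)imidazolinium tetrafluoroborate, used as the enantiomer that directs attack to the Re face of the aldehyde (to be fixed on 1-octyne as model); cod = cycloocta-1,5-diene.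

**Step 1**
Reactants: 1 (R)-(−)-linalool
Product: 3 (2R)-2-ethenyl-2,6,6-trimethyltetrahydro-2H-pyran, via alkylmercury acetate 2 (not isolated)
Conditions: Hg(OAc)2 (1.05 equiv), THF, 0 °C to rt; then 3 M NaOH, NaBH4, 0 °C
Reagents that add atoms: none
Why: Intramolecular alkoxymercuration–demercuration: the tertiary hydroxyl opens the mercurinium ion of the electron-rich trisubstituted alkene at its tertiary carbon (Markovnikov, 6-endo-trig) and NaBH4 replaces mercury by hydrogen, while the quaternary carbinol carbon is not a reacting centre and keeps its configuration.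

**Step 2**
Reactants: 3 (2R)-2-ethenyl-2,6,6-trimethyltetrahydro-2H-pyran
Product: 5 (2R)-2,6,6-trimethyltetrahydro-2H-pyran-2-carbaldehyde, via ozonide 4 (not isolated)
Conditions: O3, CH2Cl2, −78 °C; then Me2S, −78 °C to rt
Reagents that add atoms: ozone, [O-][O+]=O
Why: Ozonolysis with reductive work-up cleaves the only alkene to the aldehyde; ring A has no C–H next to oxygen and the aldehyde has no α-hydrogen, so neither ether oxidation nor epimerisation can occur.

**Step 3**
Reactants: 6 (R)-(−)-citronellyl bromide
Product: 8 (4R)-6-bromo-4-methylhexan-1-ol, via ozonide 7 (not isolated)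
Conditions: O3, CH2Cl2, −78 °C; then NaBH4, MeOH, −78 °C to rt
Reagents that add atoms: ozone, [O-][O+]=O
Why: Ozonolysis with borohydride work-up converts the trisubstituted alkene directly into the primary alcohol, the primary bromide and the methyl-bearing stereocentre being inert to ozone and to NaBH4 at low temperature.

**Step 4**
Reactants: 8 (4R)-6-bromo-4-methylhexan-1-ol
Product: 9 [(3R)-6-hydroxy-3-methylhexyl]triphenylphosphonium bromide
Conditions: PPh3 (1.1 equiv), MeCN, reflux
Reagents that add atoms: triphenylphosphine, c1ccc(cc1)P(c1ccccc1)c1ccccc1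
Why: SN2 quaternisation of triphenylphosphine by the unhindered primary bromide (phosphonium salt formation), which tolerates the free hydroxyl.

**Step 5**
Reactants: 9 [(3R)-6-hydroxy-3-methylhexyl]triphenylphosphonium bromide; 5 (2R)-2,6,6-trimethyltetrahydro-2H-pyran-2-carbaldehyde
Product: 11 (4R,6Z)-4-methyl-7-[(2R)-2,6,6-trimethyltetrahydro-2H-pyran-2-yl]hept-6-en-1-ol, via alkoxide ylide 10 (not isolated)
Conditions: NaN(SiMe3)2 (2.1 equiv), THF, 0 °C; then 5, −78 °C to rt
Reagents that add atoms: none
Why: Wittig olefination: two equivalents of base give the alkoxide ylide, whose non-stabilised ylide carbon adds to the non-enolisable α-alkoxy aldehyde to give mainly the Z-alkene, the geometry being irrelevant because the alkene is hydrogenated next and no stereocentre is touched.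

**Step 6**
Reactants: 11 (4R,6Z)-4-methyl-7-[(2R)-2,6,6-trimethyltetrahydro-2H-pyran-2-yl]hept-6-en-1-ol
Product: 12 (4S)-4-methyl-7-[(2S)-2,6,6-trimethyltetrahydro-2H-pyran-2-yl]heptan-1-ol
Conditions: H2 (1 atm), PtO2 (5 mol %), EtOAc, rt
Reagents that add atoms: none
Why: Heterogeneous catalytic hydrogenation of the 1,2-disubstituted alkene, with platinum rather than palladium chosen to suppress hydrogenolysis of the allylic tertiary C–O bond of ring A (the descriptors change only because the priorities change).

**Step 7**
Reactants: 12 (4S)-4-methyl-7-[(2S)-2,6,6-trimethyltetrahydro-2H-pyran-2-yl]heptan-1-ol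
Product: 13 (2S)-2-[(4S)-7-iodo-4-methylheptyl]-2,6,6-trimethyltetrahydro-2H-pyran
Conditions: I2, PPh3, imidazole, CH2Cl2, 0 °C to rt
Reagents that add atoms: iodine, II
Why: Appel-type (Garegg–Samuelsson) iodination, in which the primary alkoxyphosphonium ion is displaced by iodide in an SN2 step under neutral conditions that leave the tertiary ether untouched.

**Step 8**
Reactants: 13 (2S)-2-[(4S)-7-iodo-4-methylheptyl]-2,6,6-trimethyltetrahydro-2H-pyran
Product: 14 (2S)-2,6,6-trimethyl-2-[(4R)-4-methylnon-8-yn-1-yl]tetrahydro-2H-pyran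
Conditions: LiC≡CH·H2NCH2CH2NH2 (3 equiv), DMSO, 10 °C to rt
Reagents that add atoms: lithium acetylide–ethylenediamine complex, [Li+].[C-]#C.NCCN
Why: SN2 alkylation of lithium acetylide by the unhindered primary iodide in DMSO, a standard terminal alkyne synthesis in which substitution should outrun E2 elimination.

**Step 9**
Reactants: 14 (2S)-2,6,6-trimethyl-2-[(4R)-4-methylnon-8-yn-1-yl]tetrahydro-2H-pyran; 15 (tert-butyldimethylsilyloxy)acetaldehyde
Product: 16 (2R,7R)-1-(tert-butyldimethylsilyloxy)-7-methyl-3-methylidene-2-(triisopropylsilyloxy)-10-[(2S)-2,6,6-trimethyltetrahydro-2H-pyran-2-yl]decane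
Conditions: Ni(cod)2 (10 mol %), L·HBF4 (10 mol %), KOtBu (10 mol %), iPr3SiH (2 equiv), 15 (1.5 equiv), THF, rt, 14 added over 4 h
Reagents that add atoms: triisopropylsilane, CC(C)[SiH](C(C)C)C(C)C
Why: Proposed new method: zerovalent nickel carrying the bulky chiral carbene binds alkyne 14 and aldehyde 15 and undergoes oxidative cyclisation to a five-membered oxanickelacycle of divalent nickel in which the bond between the internal alkyne carbon and the carbonyl carbon (C3–C2) is made; σ-bond metathesis of the Ni–O bond with iPr3SiH and C–H reductive elimination then release the silyl-protected allylic alcohol and return zerovalent nickel. The closest known reaction types are the Ni(cod)2/N-heterocyclic carbene/silane reductive coupling of aldehydes with terminal alkynes, which a large carbene ligand steers to the 1,1-disubstituted (branched) allylic silyl ether, and its enantioselective version with bulky twofold-symmetric carbenes on internal alkynes; new here is the demand for both controls at once on a terminal aliphatic alkyne and an α-silyloxy aldehyde. No ring of the product is closed, the metallacycle being a transient catalyst-bound species. The single new stereocentre C2 is set by the chiral ligand alone, which must direct the alkenyl carbon to the Re face of 15 (giving 2R), the stereocentres of 14 being too remote to interfere. The step needs branch selectivity, which the maximal size difference of the two alkyne substituents (H against an unbranched CH2 chain) secures because the large ligand forces the hydrogen-bearing carbon next to nickel, and it needs chemoselectivity against alkyne oligomerisation and aldehyde hydrosilylation, which slow addition of 14 and the bulky silane secure, the fully substituted ring ether offering no coordinating or reactive site.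

**Step 10**
Reactants: 16 (2R,7R)-1-(tert-butyldimethylsilyloxy)-7-methyl-3-methylidene-2-(triisopropylsilyloxy)-10-[(2S)-2,6,6-trimethyltetrahydro-2H-pyran-2-yl]decane
Product: 17 (2R,7R)-7-methyl-3-methylidene-10-[(2S)-2,6,6-trimethyltetrahydro-2H-pyran-2-yl]decane-1,2-diol
Conditions: Bu4NF (3 equiv), THF, rt to 45 °C
Reagents that add atoms: none
Why: Fluoride-induced cleavage of both silyl ethers driven by Si–F bond formation; no C–O bond at C2 is broken, so the configuration set in step 9 is kept.

**Step 11**
Reactants: 17 (2R,7R)-7-methyl-3-methylidene-10-[(2S)-2,6,6-trimethyltetrahydro-2H-pyran-2-yl]decane-1,2-diol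
Product: 18 (2R,7R)-7-methyl-3-methylidene-10-[(2S)-2,6,6-trimethyltetrahydro-2H-pyran-2-yl]decane-1,2-diyl diacetate
Conditions: Ac2O, pyridine, DMAP (cat.), CH2Cl2, 0 °C to rt
Reagents that add atoms: acetic anhydride, CC(=O)OC(C)=O
Why: DMAP-catalysed acetylation of the primary and the secondary allylic hydroxyl with retention at C2, since only O–H bonds react.

**Compound list**

1 | (R)-(−)-linalool, (3R)-3,7-dimethylocta-1,6-dien-3-ol | C=C[C@@](O)(C)CCC=C(C)C | starting material
2 | acetoxy[(6R)-6-ethenyl-2,2,6-trimethyltetrahydro-2H-pyran-3-yl]mercury (C3 epimers) | C=C[C@@]1(C)CCC([Hg]OC(C)=O)C(C)(C)O1 | intermediate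
3 | (2R)-2-ethenyl-2,6,6-trimethyltetrahydro-2H-pyran ((R)-linaloyl oxide) | C=C[C@@]1(C)CCCC(C)(C)O1 | intermediate
4 | 3-[(2R)-2,6,6-trimethyltetrahydro-2H-pyran-2-yl]-1,2,4-trioxolane | C1(OCOO1)[C@@]2(C)CCCC(C)(C)O2 | intermediate
5 | (2R)-2,6,6-trimethyltetrahydro-2H-pyran-2-carbaldehyde | O=C[C@@]1(C)CCCC(C)(C)O1 | intermediate
6 | (R)-(−)-citronellyl bromide, (6R)-8-bromo-2,6-dimethyloct-2-ene | CC(C)=CCC[C@@H](C)CCBr | starting material
7 | 3-[(3R)-5-bromo-3-methylpentyl]-5,5-dimethyl-1,2,4-trioxolane | CC1(C)OOC(CC[C@@H](C)CCBr)O1 | intermediate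
8 | (4R)-6-bromo-4-methylhexan-1-ol | OCCC[C@@H](C)CCBr | intermediate
9 | [(3R)-6-hydroxy-3-methylhexyl]triphenylphosphonium bromide | OCCC[C@@H](C)CC[P+](c1ccccc1)(c1ccccc1)c1ccccc1.[Br-] | intermediate
10 | sodium (4R)-4-methyl-6-(triphenylphosphoranylidene)hexan-1-olate | [Na+].[O-]CCC[C@@H](C)CC=P(c1ccccc1)(c1ccccc1)c1ccccc1 | intermediate
11 | (4R,6Z)-4-methyl-7-[(2R)-2,6,6-trimethyltetrahydro-2H-pyran-2-yl]hept-6-en-1-ol | OCCC[C@@H](C)C/C=C\[C@@]1(C)CCCC(C)(C)O1 | intermediate
12 | (4S)-4-methyl-7-[(2S)-2,6,6-trimethyltetrahydro-2H-pyran-2-yl]heptan-1-ol | OCCC[C@@H](C)CCC[C@@]1(C)CCCC(C)(C)O1 | intermediate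
13 | (2S)-2-[(4S)-7-iodo-4-methylheptyl]-2,6,6-trimethyltetrahydro-2H-pyran | ICCC[C@@H](C)CCC[C@@]1(C)CCCC(C)(C)O1 | intermediate
14 | (2S)-2,6,6-trimethyl-2-[(4R)-4-methylnon-8-yn-1-yl]tetrahydro-2H-pyran | C#CCCC[C@@H](C)CCC[C@@]1(C)CCCC(C)(C)O1 | intermediate
15 | (tert-butyldimethylsilyloxy)acetaldehyde | O=CCO[Si](C)(C)C(C)(C)C | starting material
16 | (2R,7R)-1-(tert-butyldimethylsilyloxy)-7-methyl-3-methylidene-2-(triisopropylsilyloxy)-10-[(2S)-2,6,6-trimethyltetrahydro-2H-pyran-2-yl]decane | C=C(CCC[C@@H](C)CCC[C@@]1(C)CCCC(C)(C)O1)[C@H](CO[Si](C)(C)C(C)(C)C)O[Si](C(C)C)(C(C)C)C(C)C | intermediate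
17 | (2R,7R)-7-methyl-3-methylidene-10-[(2S)-2,6,6-trimethyltetrahydro-2H-pyran-2-yl]decane-1,2-diol | C=C(CCC[C@@H](C)CCC[C@@]1(C)CCCC(C)(C)O1)[C@H](CO)O | intermediate
18 | (2R,7R)-7-methyl-3-methylidene-10-[(2S)-2,6,6-trimethyltetrahydro-2H-pyran-2-yl]decane-1,2-diyl diacetate | C=C(CCC[C@@H](C)CCC[C@@]1(C)CCCC(C)(C)O1)[C@H](COC(C)=O)OC(C)=O | target

**Step count and risks**

Total step count: 11. Longest linear sequence: 9 steps (1, 2, 5–11; the branch 3, 4, 5–11 is equally long).

Steps most likely to fail:

1. Step 9 (proposed new method). The chiral carbene may discriminate the two faces of the small aldehyde insufficiently, branch selectivity may erode toward the linear E-allylic silyl ether, and the terminal alkyne may oligomerise faster than it couples. The fallback uses known chemistry, sets out from 14 and returns at 17. Hydroalumination of 14 with iBu2AlH catalysed by NiCl2(dppp) (dppp = 1,3-bis(diphenylphosphino)propane) in THF should place aluminium on the internal carbon and give the alkenylalane F1. Iodinolysis with I2 at −78 to 0 °C should give the 2-iodoalk-1-ene F2. A catalytic asymmetric Nozaki–Hiyama–Kishi coupling of F2 with 15 (CrCl2 with a chiral oxazoline sulfonamide ligand, NiCl2·(2,9-dimethyl-1,10-phenanthroline), Mn, Zr(C5H5)2Cl2, LiCl, MeCN, rt) should give the mono-silylated allylic alcohol F3 with the 2R configuration. Bu4NF in THF then gives diol 17.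

2. Step 5. Addition of the alkoxide-bearing ylide to the neopentyl-type aldehyde may be slow, so that the ylide decays and the volatile aldehyde is lost. The fallback sets out from 6 and 5 and returns at 12, bypassing 8, 9 and 11. Bromide 6 is converted with Mg in THF into the Grignard reagent F4, which should add to 5 at −78 to 0 °C to give the secondary alcohol F5 as a mixture of carbinol epimers. NaH, CS2 and MeI give the xanthate F6, and Barton–McCombie deoxygenation (Bu3SnH, AIBN, toluene, 110 °C) gives the deoxygenated alkene F7. Ozonolysis of F7 in CH2Cl2 at −78 °C gives the ozonide F8, which is reduced in the same flask with NaBH4/MeOH to alcohol 12.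

3. Step 1. Divalent mercury may also attack the vinyl group, ring closure may leak to the 5-exo tetrahydrofuran, and the radical formed on demercuration may revert to the open alkene or add to the vinyl group. The fallback sets out from 1 and returns at 3. Selenoetherification of 1 with N-(phenylselanyl)phthalimide and catalytic camphorsulfonic acid in CH2Cl2, a reversible ring closure under thermodynamic control that favours the six-membered ether, should give the 3-phenylselanyl tetrahydropyran F9. Reduction of the C–Se bond with Bu3SnH and AIBN in toluene at 80 °C gives 3.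

**Further compounds**

F1 | step 9 | diisobutyl{(6S)-6-methyl-9-[(2S)-2,6,6-trimethyltetrahydro-2H-pyran-2-yl]non-1-en-2-yl}alumane | C=C(CCC[C@@H](C)CCC[C@@]1(C)CCCC(C)(C)O1)[Al](CC(C)C)CC(C)C
F2 | step 9 | (2S)-2-[(4S)-8-iodo-4-methylnon-8-en-1-yl]-2,6,6-trimethyltetrahydro-2H-pyran | C=C(I)CCC[C@@H](C)CCC[C@@]1(C)CCCC(C)(C)O1
F3 | step 9 | (2R,7R)-1-(tert-butyldimethylsilyloxy)-7-methyl-3-methylidene-10-[(2S)-2,6,6-trimethyltetrahydro-2H-pyran-2-yl]decan-2-ol | C=C(CCC[C@@H](C)CCC[C@@]1(C)CCCC(C)(C)O1)[C@H](CO[Si](C)(C)C(C)(C)C)O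
F4 | step 5 | bromo[(3R)-3,7-dimethyloct-6-en-1-yl]magnesium | CC(C)=CCC[C@@H](C)CC[Mg]Br
F5 | step 5 | (4R)-4,8-dimethyl-1-[(2R)-2,6,6-trimethyltetrahydro-2H-pyran-2-yl]non-7-en-1-ol (C1 epimers) | CC(C)=CCC[C@@H](C)CCC(O)[C@@]1(C)CCCC(C)(C)O1
F6 | step 5 | O-{(4R)-4,8-dimethyl-1-[(2R)-2,6,6-trimethyltetrahydro-2H-pyran-2-yl]non-7-en-1-yl} S-methyl carbonodithioate (C1 epimers) | CC(C)=CCC[C@@H](C)CCC(OC(=S)SC)[C@@]1(C)CCCC(C)(C)O1
F7 | step 5 | (2S)-2-[(4S)-4,8-dimethylnon-7-en-1-yl]-2,6,6-trimethyltetrahydro-2H-pyran | CC(C)=CCC[C@@H](C)CCC[C@@]1(C)CCCC(C)(C)O1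
F8 | step 5 | 3,3-dimethyl-5-{(3S)-3-methyl-6-[(2S)-2,6,6-trimethyltetrahydro-2H-pyran-2-yl]hexyl}-1,2,4-trioxolane | CC1(C)OOC(CC[C@@H](C)CCC[C@@]2(C)CCCC(C)(C)O2)O1
F9 | step 1 | (6R)-6-ethenyl-2,2,6-trimethyl-3-(phenylselanyl)tetrahydro-2H-pyran (C3 epimers) | C=C[C@@]1(C)CCC([Se]c2ccccc2)C(C)(C)O1
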